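Ring C of the middle flavan unit is disconnected across O1–C2 and C3–C4. Its ring A, with O1, C8a, C4a and C4, becomes an ortho-quinone methide heterodiene that already carries the upper epicatechin gallate on C8 and C8 of the terminal catechin on C4; C2, C3, ring B and the second gallate arrive together as a (Z)-enol gallate of an arylacetaldehyde. One acid-catalysed inverse-demand oxa-[4+2] cycloaddition closes ring C, completes the trimer skeleton and sets C2, C3 and C4. The quinone methide precursor is a doubly electron-rich ortho-hydroxybenzhydrol, assembled from an 8-lithiocatechin and a salicylaldehyde; global hydrogenolysis finishes the synthesis.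

Key step: step 11

Remarks on the chemistry:
- The target is read as epicatechin-3-O-gallate-(4β→8)-epicatechin-3-O-gallate-(4β→8)-catechin. α/β refer to the usual flavan orientation, in which the 2-aryl group of the natural 2R series is α. Upper and middle units are 2,3-cis-3,4-trans; the terminal unit is 2,3-trans with a free 3-OH.
- The diaryl carbinol made in step 8 is used as a mixture of epimers at the carbinol carbon, because this centre becomes trigonal in the key step.
- All numbered starting materials are taken as commercial.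

Step 1
Reactants: 1 (−)-epicatechin; 2 benzyl bromide
Product: 3 5,7,3',4'-tetra-O-benzyl-(−)-epicatechin
Conditions: BnBr (4.4 equiv), K2CO3, DMF, 0 °C → rt
Reagents that add atoms: benzyl bromide 2, BrCc1ccccc1
Why: Williamson etherification in which carbonate alkylates only the four phenols and leaves the secondary 3-OH and both stereocentres untouched.

Step 2
Reactants: 3 5,7,3',4'-tetra-O-benzyl-(−)-epicatechin; 4 2-ethoxyethanol
Product: 5 5,7,3',4'-tetra-O-benzyl-4β-(2-ethoxyethoxy)epicatechin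
Conditions: DDQ (2 equiv), 2-ethoxyethanol (5 equiv), CH2Cl2, rt
Reagents that add atoms: 2-ethoxyethanol 4, CCOCCO
Why: DDQ benzylic oxidation (hydride abstraction from C4) should give the ring-A-stabilised flavan-4-yl cation, which the alcohol traps anti to the 3α-hydroxyl to set the 4β (3,4-trans) ether.

Step 3
Reactants: 5 5,7,3',4'-tetra-O-benzyl-4β-(2-ethoxyethoxy)epicatechin; 6 3,4,5-tris(benzyloxy)benzoic acid
Product: 7 5,7,3',4'-tetra-O-benzyl-4β-(2-ethoxyethoxy)epicatechin 3-O-[3,4,5-tris(benzyloxy)benzoate]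
Conditions: 6 (1.5 equiv), DCC, 4-(dimethylamino)pyridine (cat.), CH2Cl2, rt
Reagents that add atoms: 3,4,5-tris(benzyloxy)benzoic acid 6, OC(=O)c1cc(OCc2ccccc2)c(OCc2ccccc2)c(OCc2ccccc2)c1
Why: Steglich esterification acylates the only free hydroxyl under neutral conditions that leave the C4 acetal-type ether intact.

Step 4
Reactants: 7 5,7,3',4'-tetra-O-benzyl-4β-(2-ethoxyethoxy)epicatechin 3-O-[3,4,5-tris(benzyloxy)benzoate]; 8 2,4,6-trihydroxybenzaldehyde
Product: 9 2,4,6-trihydroxy-3-[hepta-O-benzyl-epicatechin-3-O-gallate-4β-yl]benzaldehyde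
Conditions: 8 (5 equiv), BF3·OEt2 (0.5 equiv), THF/CH2Cl2, −20 → 0 °C
Reagents that add atoms: 2,4,6-trihydroxybenzaldehyde 8, O=Cc1c(O)cc(O)cc1O
Why: Friedel–Crafts arylation of the flavan-4-yl cation, in which the two free ring positions of 8 are equivalent (one regioisomer) and the participating 3α-galloyloxy group blocks the α face so that the new C4–aryl bond should form β (3,4-trans).

Step 5
Reactants: 9 2,4,6-trihydroxy-3-[hepta-O-benzyl-epicatechin-3-O-gallate-4β-yl]benzaldehyde; 2 benzyl bromide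
Product: 10 4,6-bis(benzyloxy)-2-hydroxy-3-[hepta-O-benzyl-epicatechin-3-O-gallate-4β-yl]benzaldehyde
Conditions: BnBr (2.1 equiv), K2CO3 (2.2 equiv), DMF, 0 °C → rt
Reagents that add atoms: benzyl bromide 2, BrCc1ccccc1
Why: Regioselective Williamson etherification, expected to leave free the 2-OH (future O1), which is flanked by the formyl and flavanyl groups and held in the hydrogen bond to C=O, as in the selective dialkylation of 3-substituted 2,4,6-trihydroxyaryl carbonyl compounds.

Step 6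
Reactants: 11 (+)-catechin; 2 benzyl bromide
Product: 12 3,5,7,3',4'-penta-O-benzyl-(+)-catechin
Conditions: BnBr (4.4 equiv), K2CO3, DMF, rt; then NaH (1.3 equiv), BnBr (1.2 equiv), 0 °C → rt
Reagents that add atoms: benzyl bromide 2, BrCc1ccccc1
Why: Two-stage Williamson etherification (phenols with carbonate, then the 3-OH as its sodium alkoxide), which keeps the phenoxides from C-alkylation and does not touch C2 or C3.

Step 7
Reactants: 12 3,5,7,3',4'-penta-O-benzyl-(+)-catechin; 13 N-bromosuccinimide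
Product: 14 8-bromo-3,5,7,3',4'-penta-O-benzyl-(+)-catechin
Conditions: NBS (1.0 equiv), CH2Cl2, −20 °C
Reagents that add atoms: N-bromosuccinimide 13, O=C1CCC(=O)N1Br
Why: Electrophilic aromatic bromination, which in benzylated catechins is known to take place at C8 of the phloroglucinol ring in preference to C6.

Step 8
Reactants: 14 8-bromo-3,5,7,3',4'-penta-O-benzyl-(+)-catechin; 10 4,6-bis(benzyloxy)-2-hydroxy-3-[hepta-O-benzyl-epicatechin-3-O-gallate-4β-yl]benzaldehyde
Product: 16 diaryl carbinol [4,6-bis(benzyloxy)-2-hydroxy-3-(flavan-4β-yl)phenyl][penta-O-benzylcatechin-8-yl]methanol, via aryllithium 15 (not isolated)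
Conditions: n-BuLi (1.05 equiv to 14), THF, −78 °C; then 10 (0.45 equiv), −78 → −40 °C; aq NH4Cl, rapid neutral work-up
Reagents that add atoms: none
Why: Bromine–lithium exchange followed by 1,2-addition to the aldehyde, in which the first equivalent of aryllithium deprotonates the phenol and the second should add to the formyl group faster than to the hindered gallate ester at −78 °C; the new carbinol centre is not controlled and need not be.

Step 9
Reactants: 17 3,4-bis(benzyloxy)benzaldehyde; 18 dimethyl (1-diazo-2-oxopropyl)phosphonate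
Product: 19 1,2-bis(benzyloxy)-4-ethynylbenzene
Conditions: 18 (1.2 equiv), K2CO3, MeOH, rt
Reagents that add atoms: dimethyl (1-diazo-2-oxopropyl)phosphonate 18, COP(=O)(OC)C(=[N+]=[N-])C(C)=O
Why: Seyferth–Gilbert homologation in the Ohira–Bestmann variant converts a non-enolisable aryl aldehyde into the terminal alkyne under mild base.

Step 10
Reactants: 19 1,2-bis(benzyloxy)-4-ethynylbenzene; 6 3,4,5-tris(benzyloxy)benzoic acid
Product: 20 (Z)-2-[3,4-bis(benzyloxy)phenyl]ethenyl 3,4,5-tris(benzyloxy)benzoate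
Conditions: [RuCl2(p-cymene)]2 (1 mol %), P(4-ClC6H4)3 (3 mol %), 4-(dimethylamino)pyridine (4 mol %), toluene, 60 °C
Reagents that add atoms: 3,4,5-tris(benzyloxy)benzoic acid 6, OC(=O)c1cc(OCc2ccccc2)c(OCc2ccccc2)c(OCc2ccccc2)c1
Why: Ruthenium-catalysed anti-Markovnikov addition of a carboxylic acid to a terminal alkyne through a ruthenium vinylidene, which with this catalyst system is known to deliver the (Z)-enol ester.

Step 11
Reactants: 16 diaryl carbinol; 20 (Z)-2-[3,4-bis(benzyloxy)phenyl]ethenyl 3,4,5-tris(benzyloxy)benzoate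
Product: 22 nonadeca-O-benzyl-[epicatechin-3-O-gallate-(4β→8)-epicatechin-3-O-gallate-(4β→8)-catechin], via o-quinone methide 21 (not isolated)
Conditions: 20 (2 equiv), 3,3'-bis(2,4,6-triisopropylphenyl)-1,1'-binaphthyl-2,2'-diyl hydrogen phosphate (10 mol %; its enantiomer chosen to deliver 22), 5 Å molecular sieves, CH2Cl2, −20 °C → rt
Reagents that add atoms: none
Why: The phosphoric acid should dehydrate 16 to the hydrogen-bonded o-quinone methide 21, whose electrophilic C4 is attacked by the acyloxy-bearing alkene carbon (future C3) while the benzylic carbon (future C2), its positive charge stabilised by the 3,4-dibenzyloxyphenyl ring, is captured by O1 in a concerted but asynchronous inverse-electron-demand oxa-Diels–Alder reaction. The closest known reaction type is the chiral-phosphoric-acid-catalysed [4+2] cycloaddition of o-quinone methides generated from o-hydroxybenzhydrols with β-substituted styrenes to give 2,3,4-trisubstituted chromans. Ring C of the middle unit is closed as a [4π+2π] cycloaddition; in the stepwise limit, C3–C4 bond formation is followed by a 6-exo-trig oxa-closure onto the quinoid benzylic cation. C2 and C3 should become cis because the (Z)-alkene adds suprafacially; C4 should become trans to C3 because an exo-type transition state places C3–H, not the galloyloxy group, between the two aryl groups on C4 and keeps both alkene substituents away from the peri C5 benzyloxy group (the (Z)-quinone methide/endo alternative converges on the same isomer); the absolute sense (2α-aryl, 3α-acyloxy, 4β-aryl) is to be imposed by the chiral phosphate, which ion-pairs with O1–H and shields one face of 21. The step needs the regiochemistry O1→C2 and C4→C3, secured because the ester oxygen is a far weaker donor than the 4-benzyloxyaryl ring, so that 20 reacts as a styrene and not as an enol ether; it also needs the exo and facial selectivity just described. Because the upper and terminal units are enantiopure, any wrong-face or endo adduct is a diastereomer removable by chromatography, and the mild acid should leave the acid-labile C4–C8 interflavan bond of the upper unit intact.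

Step 12
Reactants: 22 nonadeca-O-benzyl trimer
Product: 23 epicatechin-3-O-gallate-(4β→8)-epicatechin-3-O-gallate-(4β→8)-catechin (target, CNP0269915.2)
Conditions: H2 (1 atm), Pd(OH)2/C, THF/MeOH/H2O, rt
Reagents that add atoms: none
Why: Catalytic hydrogenolysis cleaves all nineteen benzyl ethers (including the terminal 3-O-benzyl) while the gallate esters, the cyclic benzylic C2–O1 ethers and the interflavan bonds are known to survive these conditions, so no stereocentre is touched.

Compound list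
1 | (−)-epicatechin | O[C@@H]1Cc2c(O)cc(O)cc2O[C@@H]1c1ccc(O)c(O)c1 | starting material
2 | benzyl bromide | BrCc1ccccc1 | starting material
3 | 5,7,3',4'-tetra-O-benzyl-(−)-epicatechin | O[C@@H]1Cc2c(OCc3ccccc3)cc(OCc3ccccc3)cc2O[C@@H]1c1ccc(OCc2ccccc2)c(OCc2ccccc2)c1 | intermediate
4 | 2-ethoxyethanol | CCOCCO | starting material
5 | 5,7,3',4'-tetra-O-benzyl-4β-(2-ethoxyethoxy)epicatechin | CCOCCO[C@H]1c2c(OCc3ccccc3)cc(OCc3ccccc3)cc2O[C@H](c2ccc(OCc3ccccc3)c(OCc3ccccc3)c2)[C@@H]1O | intermediate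
6 | 3,4,5-tris(benzyloxy)benzoic acid | OC(=O)c1cc(OCc2ccccc2)c(OCc2ccccc2)c(OCc2ccccc2)c1 | starting material
7 | 5,7,3',4'-tetra-O-benzyl-4β-(2-ethoxyethoxy)epicatechin 3-O-[3,4,5-tris(benzyloxy)benzoate] | CCOCCO[C@H]1c2c(OCc3ccccc3)cc(OCc3ccccc3)cc2O[C@H](c2ccc(OCc3ccccc3)c(OCc3ccccc3)c2)[C@@H]1OC(=O)c1cc(OCc2ccccc2)c(OCc2ccccc2)c(OCc2ccccc2)c1 | intermediate
8 | 2,4,6-trihydroxybenzaldehyde | O=Cc1c(O)cc(O)cc1O | starting material
9 | 2,4,6-trihydroxy-3-[hepta-O-benzyl-epicatechin-3-O-gallate-4β-yl]benzaldehyde | O=Cc1c(O)cc(O)c(c1O)[C@H]1c2c(OCc3ccccc3)cc(OCc3ccccc3)cc2O[C@H](c2ccc(OCc3ccccc3)c(OCc3ccccc3)c2)[C@@H]1OC(=O)c1cc(OCc2ccccc2)c(OCc2ccccc2)c(OCc2ccccc2)c1 | intermediate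
10 | 4,6-bis(benzyloxy)-2-hydroxy-3-[hepta-O-benzyl-epicatechin-3-O-gallate-4β-yl]benzaldehyde | O=Cc1c(OCc2ccccc2)cc(OCc2ccccc2)c(c1O)[C@H]1c2c(OCc3ccccc3)cc(OCc3ccccc3)cc2O[C@H](c2ccc(OCc3ccccc3)c(OCc3ccccc3)c2)[C@@H]1OC(=O)c1cc(OCc2ccccc2)c(OCc2ccccc2)c(OCc2ccccc2)c1 | intermediate
11 | (+)-catechin | O[C@H]1Cc2c(O)cc(O)cc2O[C@@H]1c1ccc(O)c(O)c1 | starting material
12 | 3,5,7,3',4'-penta-O-benzyl-(+)-catechin | c1ccccc1CO[C@H]1Cc2c(OCc3ccccc3)cc(OCc3ccccc3)cc2O[C@@H]1c1ccc(OCc2ccccc2)c(OCc2ccccc2)c1 | intermediate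
13 | N-bromosuccinimide | O=C1CCC(=O)N1Br | starting material
14 | 8-bromo-3,5,7,3',4'-penta-O-benzyl-(+)-catechin | c1ccccc1CO[C@H]1Cc2c(OCc3ccccc3)cc(OCc3ccccc3)c(Br)c2O[C@@H]1c1ccc(OCc2ccccc2)c(OCc2ccccc2)c1 | intermediate
15 | 8-lithio-3,5,7,3',4'-penta-O-benzyl-(+)-catechin | c1ccccc1CO[C@H]1Cc2c(OCc3ccccc3)cc(OCc3ccccc3)c([Li])c2O[C@@H]1c1ccc(OCc2ccccc2)c(OCc2ccccc2)c1 | intermediate
16 | diaryl carbinol: [4,6-bis(benzyloxy)-2-hydroxy-3-(hepta-O-benzyl-epicatechin-3-O-gallate-4β-yl)phenyl][penta-O-benzylcatechin-8-yl]methanol, epimer mixture at the carbinol carbon | OC(c1c(OCc2ccccc2)cc(OCc2ccccc2)c2c1O[C@H](c1ccc(OCc3ccccc3)c(OCc3ccccc3)c1)[C@@H](OCc1ccccc1)C2)c1c(OCc2ccccc2)cc(OCc2ccccc2)c([C@H]2c3c(OCc4ccccc4)cc(OCc4ccccc4)cc3O[C@H](c3ccc(OCc4ccccc4)c(OCc4ccccc4)c3)[C@@H]2OC(=O)c2cc(OCc3ccccc3)c(OCc3ccccc3)c(OCc3ccccc3)c2)c1O | intermediate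
17 | 3,4-bis(benzyloxy)benzaldehyde | O=Cc1ccc(OCc2ccccc2)c(OCc2ccccc2)c1 | starting material
18 | dimethyl (1-diazo-2-oxopropyl)phosphonate | COP(=O)(OC)C(=[N+]=[N-])C(C)=O | starting material
19 | 1,2-bis(benzyloxy)-4-ethynylbenzene | C#Cc1ccc(OCc2ccccc2)c(OCc2ccccc2)c1 | intermediate
20 | (Z)-2-[3,4-bis(benzyloxy)phenyl]ethenyl 3,4,5-tris(benzyloxy)benzoate | O=C(O/C=C\c1ccc(OCc2ccccc2)c(OCc2ccccc2)c1)c1cc(OCc2ccccc2)c(OCc2ccccc2)c(OCc2ccccc2)c1 | intermediate
21 | o-quinone methide of the middle ring A (C4=C4a, C8a=O), C4 bearing penta-O-benzylcatechin-8-yl, C8 bearing the upper flavanyl unit | O=C1C(=Cc2c(OCc3ccccc3)cc(OCc3ccccc3)c3c2O[C@H](c2ccc(OCc4ccccc4)c(OCc4ccccc4)c2)[C@@H](OCc2ccccc2)C3)C(OCc2ccccc2)=CC(OCc2ccccc2)=C1[C@H]1c2c(OCc3ccccc3)cc(OCc3ccccc3)cc2O[C@H](c2ccc(OCc3ccccc3)c(OCc3ccccc3)c2)[C@@H]1OC(=O)c1cc(OCc2ccccc2)c(OCc2ccccc2)c(OCc2ccccc2)c1 | intermediate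
22 | nonadeca-O-benzyl-[epicatechin-3-O-gallate-(4β→8)-epicatechin-3-O-gallate-(4β→8)-catechin] | O=C(O[C@@H]1[C@@H](c2c(OCc3ccccc3)cc(OCc3ccccc3)c3c2O[C@H](c2ccc(OCc4ccccc4)c(OCc4ccccc4)c2)[C@@H](OCc2ccccc2)C3)c2c(OCc3ccccc3)cc(OCc3ccccc3)c([C@H]3c4c(OCc5ccccc5)cc(OCc5ccccc5)cc4O[C@H](c4ccc(OCc5ccccc5)c(OCc5ccccc5)c4)[C@@H]3OC(=O)c3cc(OCc4ccccc4)c(OCc4ccccc4)c(OCc4ccccc4)c3)c2O[C@@H]1c1ccc(OCc2ccccc2)c(OCc2ccccc2)c1)c1cc(OCc2ccccc2)c(OCc2ccccc2)c(OCc2ccccc2)c1 | intermediate
23 | epicatechin-3-O-gallate-(4β→8)-epicatechin-3-O-gallate-(4β→8)-catechin | O=C(O[C@@H]1[C@@H](c2c(O)cc(O)c3c2O[C@H](c2ccc(O)c(O)c2)[C@@H](O)C3)c2c(O)cc(O)c([C@H]3c4c(O)cc(O)cc4O[C@H](c4ccc(O)c(O)c4)[C@@H]3OC(=O)c3cc(O)c(O)c(O)c3)c2O[C@@H]1c1ccc(O)c(O)c1)c1cc(O)c(O)c(O)c1 | target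

Total step count: 12. Longest linear sequence: 8 steps (steps 1, 2, 3, 4, 5, 8, 11, 12).

Steps most likely to fail

Step 11. The cycloaddition may proceed through the endo mode or on the wrong face of the quinone methide. A long-lived benzylic cation at C2 may lose the alkene geometry (2,3-trans ring) or be intercepted by the neighbouring ester carbonyl. The strongly stabilised quinone methide may also react too slowly. Fallback, by the known cationic interflavan coupling, setting out from 7 and 12: 7 is condensed with an excess of 12 (TMSOTf cat., CH2Cl2, −78 °C). C8 of 12 should attack the C4 cation of 7 anti to the participating 3-O-galloyl group and give the protected dimer hepta-O-benzyl-epicatechin-3-O-gallate-(4β→8)-penta-O-benzylcatechin F1. A second portion of 7 is then condensed under the same conditions with F1 in excess, at C8 of its upper unit. This comes back to the route at 22.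

Step 8. The aryllithium may attack the gallate ester, or add incompletely to the aldehyde once the ortho-phenoxide has lowered its electrophilicity. The carbinol may also ionise during work-up. Fallback, setting out from 10: the phenol is converted (Boc2O, 4-(dimethylamino)pyridine cat., CH2Cl2) into the aryl tert-butyl carbonate aldehyde F2, whose formyl group is no longer deactivated. Aryllithium 15 (1.1 equiv, −78 °C) adds to it, and the resulting alkoxide takes over the Boc group from the phenolic oxygen. A cold acetic acid quench gives the benzylic tert-butyl carbonate phenol F3. Under the acid of step 11, F3 loses tert-butyl carbonic acid and comes back to the route at 21.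

Step 5. Benzylation may go on the wrong oxygen (O1 instead of O5) or run on to the tribenzyl ether. Fallback, setting out from 7 and replacing steps 4 and 5: 7 is condensed (TMSOTf cat., CH2Cl2, −78 °C) with commercial 3,5-bis(benzyloxy)phenol (Oc1cc(OCc2ccccc2)cc(OCc2ccccc2)c1). The ortho-substituted product, 3,5-bis(benzyloxy)-2-[hepta-O-benzyl-epicatechin-3-O-gallate-4β-yl]phenol F4, is separated from the para isomer. Ortho-specific formylation of the magnesium phenoxide (MgCl2, Et3N, paraformaldehyde, MeCN, reflux) then puts the formyl group on the only free position next to the hydroxyl. This comes back to the route at 10.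

Further compounds
F1 | step 11 | hepta-O-benzyl-epicatechin-3-O-gallate-(4β→8)-penta-O-benzylcatechin | O=C(O[C@@H]1[C@@H](c2c(OCc3ccccc3)cc(OCc3ccccc3)c3c2O[C@H](c2ccc(OCc4ccccc4)c(OCc4ccccc4)c2)[C@@H](OCc2ccccc2)C3)c2c(OCc3ccccc3)cc(OCc3ccccc3)cc2O[C@@H]1c1ccc(OCc2ccccc2)c(OCc2ccccc2)c1)c1cc(OCc2ccccc2)c(OCc2ccccc2)c(OCc2ccccc2)c1
F2 | step 8 | 4,6-bis(benzyloxy)-2-(tert-butoxycarbonyloxy)-3-[hepta-O-benzyl-epicatechin-3-O-gallate-4β-yl]benzaldehyde | O=Cc1c(OCc2ccccc2)cc(OCc2ccccc2)c(c1OC(=O)OC(C)(C)C)[C@H]1c2c(OCc3ccccc3)cc(OCc3ccccc3)cc2O[C@H](c2ccc(OCc3ccccc3)c(OCc3ccccc3)c2)[C@@H]1OC(=O)c1cc(OCc2ccccc2)c(OCc2ccccc2)c(OCc2ccccc2)c1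
F3 | step 8 | tert-butyl carbonate of carbinol 16 at the benzylic oxygen, phenol free | CC(C)(C)OC(=O)OC(c1c(OCc2ccccc2)cc(OCc2ccccc2)c2c1O[C@H](c1ccc(OCc3ccccc3)c(OCc3ccccc3)c1)[C@@H](OCc1ccccc1)C2)c1c(OCc2ccccc2)cc(OCc2ccccc2)c([C@H]2c3c(OCc4ccccc4)cc(OCc4ccccc4)cc3O[C@H](c3ccc(OCc4ccccc4)c(OCc4ccccc4)c3)[C@@H]2OC(=O)c2cc(OCc3ccccc3)c(OCc3ccccc3)c(OCc3ccccc3)c2)c1O
F4 | step 5 | 3,5-bis(benzyloxy)-2-[hepta-O-benzyl-epicatechin-3-O-gallate-4β-yl]phenol | Oc1cc(OCc2ccccc2)cc(OCc2ccccc2)c1[C@H]1c2c(OCc3ccccc3)cc(OCc3ccccc3)cc2O[C@H](c2ccc(OCc3ccccc3)c(OCc3ccccc3)c2)[C@@H]1OC(=O)c1cc(OCc2ccccc2)c(OCc2ccccc2)c(OCc2ccccc2)c1
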